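**Plan**
1. Retrosynthetic cuts, in order: the three O–Si bonds; O7–C8 of the furofuran (ether closure of a 1,4-diol that comes from a lactone); C1–C2 (carbenoid C–H insertion); O3–C2 (benzyl ether) and C5–C6 (aldol); in the side unit the ring-B–CHO bond and C2'–C3' of the dihydrobenzofuran (an earlier C–H insertion).
2. Enabling feature: in the 3,7-dioxabicyclo[3.3.0]octane core, C2 carries ring A and is bonded to O3, so before closure it is the CH2 of an electron-rich benzyl ether. Through O3–C4–C5 it lies 1,5 to the fusion carbon C1, which is alpha to C8 and can hold a diazo group while C8 is a lactone carbonyl.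
3. Forward order of rings: the dihydrofuran on ring B, then the γ-lactone C6–O7–C8–C1–C5, then the tetrahydrofuran C1–C2–O3–C4–C5, and last the lactone is turned into the second cyclic ether. One silylated vanillyl alcohol supplies both ring A and ring C.
4. Stereochemistry: C2'/C3' (cis) come from a chiral dirhodium carboxylate. C5/C6 come from (S)-4-benzyloxazolidin-2-one in a magnesium-catalysed anti-aldol; the anti adduct maps onto the cis-lactone and so onto endo ring B. C1/C2 come from the substrate in the insertion (tether gives cis fusion, transition-state shape gives endo ring A).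
5. Once the endo benzylic ethers exist they meet no acid: the lactone becomes the ether by hydride reduction and base-induced displacement, and the silyl groups leave with buffered fluoride.

Key step: step 18

Abbreviations: G = 3-methoxy-4-(triisopropylsilyloxy)phenyl (protected rings A and C). DBF = (2S,3S)-2-G-7-methoxy-3-[(triisopropylsilyloxy)methyl]-2,3-dihydro-1-benzofuran-5-yl, with G and CH2OSi cis (ring B with its dihydrofuran). C1–C8 are the bicyclooctane atoms of the target and keep these labels in all precursors; primed numbers belong to the dihydrobenzofuran.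

Assumption: the sense of induction in step 7 is taken from closely related 5-bromoaryl diazoacetates, where S-configured N-phthaloyl amino acid ligands lead to 2R products, so the R-configured ligand is specified for the 2'S series needed here.

Step 1
Reactants: 1 vanillin
Product: 2 3-methoxy-4-(triisopropylsilyloxy)benzaldehyde
Conditions: iPr3SiCl, imidazole, DMF, rt
Reagents that add atoms: chlorotriisopropylsilane, CC(C)[Si](Cl)(C(C)C)C(C)C
Why: Imidazole-promoted O-silylation of a phenol; the bulky triisopropylsilyl ether is chosen because it should outlast the amine bases, hydrides, organolithium and alkoxides met later and still leave with fluoride.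

Step 2
Reactants: 2 3-methoxy-4-(triisopropylsilyloxy)benzaldehyde
Product: 3 [3-methoxy-4-(triisopropylsilyloxy)phenyl]methanol (G-CH2OH)
Conditions: NaBH4, MeOH, 0 °C
Reagents that add atoms: none
Why: Borohydride reduction of an aromatic aldehyde, which leaves the aryl silyl ether alone at 0 °C.

Step 3
Reactants: 3 G-CH2OH
Product: 4 4-(bromomethyl)-2-methoxy-1-(triisopropylsilyloxy)benzene (G-CH2Br)
Conditions: CBr4, PPh3, CH2Cl2, 0 °C
Reagents that add atoms: tetrabromomethane, BrC(Br)(Br)Br
Why: Appel bromination converts the electron-rich benzylic alcohol under neutral conditions, so neither acid-induced self-condensation nor desilylation should intervene; the bromide is made just before step 14.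

Step 4
Reactants: 5 4-bromo-2-methoxyphenol
Product: 6 4-bromo-2-iodo-6-methoxyphenol
Conditions: N-iodosuccinimide, TsOH (cat.), MeCN, rt
Reagents that add atoms: N-iodosuccinimide, O=C1CCC(=O)N1I
Why: Electrophilic aromatic iodination directed by the free hydroxyl group, whose para position is blocked by bromine and whose other ortho position is blocked by methoxy, so iodine should enter only at the remaining ortho carbon.

Step 5
Reactants: 6 4-bromo-2-iodo-6-methoxyphenol; 3 G-CH2OH
Product: 7 5-bromo-2-(G-methoxy)-1-iodo-3-methoxybenzene (the G-CH2 ether of 6)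
Conditions: PPh3, diisopropyl azodicarboxylate, THF, 0 °C → rt
Reagents that add atoms: none
Why: Mitsunobu etherification of an acidic phenol with a primary benzylic alcohol forms the O1'–C2' bond without a phenoxide salt that could shuffle the aryl silyl group.

Step 6
Reactants: 7 5-bromo-2-(G-methoxy)-1-iodo-3-methoxybenzene; 8 ethyl diazoacetate
Product: 9 ethyl 2-[5-bromo-2-(G-methoxy)-3-methoxyphenyl]-2-diazoacetate
Conditions: Pd(PPh3)4 (5 mol %), Ag2CO3 (0.5 equiv), Et3N, toluene, rt
Reagents that add atoms: none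
Why: Palladium-catalysed cross-coupling of an aryl iodide with the C–H bond of a diazoacetate, which keeps the diazo group; at room temperature zerovalent palladium should add to C–I well before C–Br, so the bromide stays for step 10.

Step 7
Reactants: 9 ethyl 2-[5-bromo-2-(G-methoxy)-3-methoxyphenyl]-2-diazoacetate
Product: 10 ethyl (2S,3R)-5-bromo-2-G-7-methoxy-2,3-dihydro-1-benzofuran-3-carboxylate (2,3-cis)
Conditions: dirhodium tetrakis[N-phthaloyl-(R)-tert-leucinate], Rh2(R-PTTL)4 (1 mol %), toluene, −60 °C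
Reagents that add atoms: none
Why: Enantioselective intramolecular 1,5 C–H insertion of a donor/acceptor dirhodium carbenoid into the benzylic ether CH2, a reaction type that gives cis-2-aryl-2,3-dihydrobenzofuran-3-carboxylates under kinetic control; the chiral carboxylate ligands select the carbenoid face and one enantiotopic hydrogen and so set C2' and C3' together.

Step 8
Reactants: 10 ethyl (2S,3R)-5-bromo-2-G-7-methoxy-2,3-dihydro-1-benzofuran-3-carboxylate
Product: 11 [(2S,3S)-5-bromo-2-G-7-methoxy-2,3-dihydro-1-benzofuran-3-yl]methanol (2,3-cis)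
Conditions: iBu2AlH (3 equiv), CH2Cl2, −78 °C; aq. potassium sodium tartrate
Reagents that add atoms: none
Why: Low-temperature aluminium hydride reduction of the ester is much faster than enolisation, so the base-labile cis relation at C3' should be carried into the alcohol, and the aryl bromide is not touched.

Step 9
Reactants: 11 [(2S,3S)-5-bromo-2-G-7-methoxy-2,3-dihydro-1-benzofuran-3-yl]methanol
Product: 12 DBF-Br, the triisopropylsilyl ether of 11
Conditions: iPr3SiCl, imidazole, DMF, rt
Reagents that add atoms: chlorotriisopropylsilane, CC(C)[Si](Cl)(C(C)C)C(C)C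
Why: Standard silylation of a primary alcohol, chosen so that all three hydroxyl groups carry the same group, survive the brief acid of step 12 and fall together in the last step.

Step 10
Reactants: 12 DBF-Br
Product: 14 DBF-CHO (2S,3S)-2-G-7-methoxy-3-[(triisopropylsilyloxy)methyl]-2,3-dihydro-1-benzofuran-5-carbaldehyde, via aryllithium 13 (not isolated)
Conditions: nBuLi, THF, −78 °C; DMF, −78 → 0 °C; H2O
Reagents that add atoms: N,N-dimethylformamide, CN(C)C=O
Why: Bromine–lithium exchange followed by formylation with DMF (Bouveault aldehyde synthesis); at −78 °C the exchange should outrun any deprotonation at C2', and the silyl ethers are inert.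

Step 11
Reactants: 15 (S)-4-benzyloxazolidin-2-one; 16 pent-4-enoyl chloride
Product: 17 (4S)-4-benzyl-3-(pent-4-enoyl)-1,3-oxazolidin-2-one
Conditions: Et3N, DMAP (cat.), CH2Cl2, 0 °C → rt
Reagents that add atoms: none
Why: DMAP-catalysed N-acylation of an oxazolidinone with an acid chloride, a routine way to the imide that leaves the auxiliary stereocentre untouched.

Step 12
Reactants: 17 (4S)-4-benzyl-3-(pent-4-enoyl)-1,3-oxazolidin-2-one; 14 DBF-CHO
Product: 19 (4S)-4-benzyl-3-{(2R)-2-[(S)-DBF(hydroxy)methyl]pent-4-enoyl}-1,3-oxazolidin-2-one (anti), via trimethylsilyl ether 18 (not isolated)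
Conditions: MgCl2 (20 mol %), Et3N, Me3SiCl, EtOAc, rt; then CF3CO2H (cat.), MeOH, rt
Reagents that add atoms: none
Why: Magnesium halide-catalysed direct anti-aldol of an N-acyloxazolidinone: the magnesium-chelated Z-enolate is attacked on the face away from the benzyl group (C5, 2R) through a boat-like arrangement that puts allyl and oxygen anti (C6, S), silylation makes the addition irreversible, and any adduct of the minor enantiomer of 14 is now a diastereomer that chromatography can remove.

Step 13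
Reactants: 19 anti-aldol imide
Product: 20 (1S,2S)-1-DBF-2-(prop-2-en-1-yl)propane-1,3-diol
Conditions: LiBH4, MeOH (1 equiv), THF, 0 °C
Reagents that add atoms: none
Why: Reductive removal of the auxiliary with LiBH4, which attacks the exocyclic imide carbonyl (C4) faster than retro-aldol or epimerisation at C5 can occur and returns the oxazolidinone.

Step 14
Reactants: 20 (1S,2S)-1-DBF-2-(prop-2-en-1-yl)propane-1,3-diol; 4 G-CH2Br
Product: 22 (1S,2S)-1-DBF-2-[(G-methoxy)methyl]pent-4-en-1-ol, via stannylene acetal 21 (not isolated)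
Conditions: Bu2SnO, toluene, reflux (azeotropic removal of water); then 4, Bu4NBr, 60 °C
Reagents that add atoms: none
Why: Regioselective O-alkylation through a dibutylstannylene acetal, in which the unhindered primary oxygen is the more nucleophilic one, so the ring-A benzyl group should go onto the C4 oxygen (O3–C2 bond) under neutral conditions while the C6 hydroxyl stays free.

Step 15
Reactants: 22 (1S,2S)-1-DBF-2-[(G-methoxy)methyl]pent-4-en-1-ol
Product: 24 (4S,5S)-5-DBF-4-[(G-methoxy)methyl]oxolan-2-ol (anomer mixture), via hydroxy aldehyde 23 (not isolated)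
Conditions: OsO4 (2 mol %), NaIO4, 2,6-lutidine, dioxane–H2O, rt
Reagents that add atoms: sodium periodate, [Na+].[O-]I(=O)(=O)=O
Why: Lemieux–Johnson cleavage removes the terminal CH2 without touching the electron-rich arenes (safer here than ozone), and the C8 aldehyde is trapped at once by the C6 hydroxyl as the five-membered lactol.

Step 16
Reactants: 24 lactol
Product: 25 (4S,5S)-5-DBF-4-[(G-methoxy)methyl]oxolan-2-one (4,5-cis)
Conditions: nPr4N[RuO4] (5 mol %), N-methylmorpholine N-oxide, 4 Å MS, CH2Cl2, rt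
Reagents that add atoms: none
Why: Ley–Griffith oxidation of a lactol to the lactone under neutral conditions, so the acid-labile benzylic C6–O7 bond of the cis-lactone cannot ionise and the benzyl ether is not oxidised.

Step 17
Reactants: 25 cis-lactone
Product: 27 (4S,5S)-3-diazo-5-DBF-4-[(G-methoxy)methyl]oxolan-2-one (4,5-cis), via trifluoroacetyl lactone 26 (not isolated)
Conditions: LiN(SiMe3)2, THF, −78 °C; CF3CO2CH2CF3; dilute HCl wash; then MsN3, Et3N, H2O, MeCN, rt
Reagents that add atoms: methanesulfonyl azide, CS(=O)(=O)N=[N+]=[N-]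
Why: Detrifluoroacetylative (deacylative Regitz-type) diazo transfer: Claisen acylation at C1 makes the position acidic enough for amine-mediated transfer from the sulfonyl azide, the activating group leaves as the acyl sulfonamide, and only C1 is enolised so C5 and C6 are safe.

Step 18
Reactants: 27 cis-diazolactone
Product: 28 (1R,2S,5S,6S)-6-DBF-2-G-3,7-dioxabicyclo[3.3.0]octan-8-one (both aryl groups endo)
Conditions: Rh2(OAc)4 (2 mol %), CH2Cl2, reflux, slow addition of 27 (syringe pump, high dilution)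
Reagents that add atoms: none
Why: Rh2(OAc)4 takes N2 out of 27 and leaves an electrophilic dirhodium carbenoid at C1, whose empty orbital meets one C2–H bond of the ring-A benzyl ether in a concerted three-centre, hydride-like transfer that makes C1–C2 and C1–H at once and frees the catalyst. The closest known reaction type is the dirhodium-catalysed 1,5 C–H insertion of 4-(benzyloxymethyl)-3-diazo-γ-butyrolactones to 2-endo-aryl furofuranones, established for lactones with trans C5/C6 substituents; the same substrate class is used here as its cis isomer. One ring is closed, the tetrahydrofuran C1–C2–O3–C4–C5, by C–C bond formation through a chair-like six-centre array (C1, C5, C4, O3, C2 and the migrating H), the usual five-ring mode of carbenoid insertion. C1 is fixed by the tether: the three-atom arm hangs from one face of C5 and can reach only that face of the planar carbenoid, so the rings must be cis-fused with H1 syn to H5. C2 is fixed by the choice between its two diastereotopic hydrogens: in the favoured array ring A lies pseudo-equatorial and points under the flat C8 carbonyl, away from the acetate wall of the departing metal, which leaves H2 syn to H1 and ring A endo. The step needs site selectivity for C2–H over a 1,2-hydride shift from C5–H and over carbene coupling; the lone pair of O3 and the electron-rich ring A stabilise the positive charge building at C2, no other C–H lies within five-ring reach, and slow addition keeps the diazo concentration low.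

Step 19
Reactants: 28 endo,endo-furofuranone
Product: 29 (S)-DBF[(3S,4S,5S)-5-G-4-(hydroxymethyl)oxolan-3-yl]methanol (C6 carbinol and C8 primary alcohol; all-cis tetrahydrofuran)
Conditions: LiAlH4, THF, 0 °C; aq. NaOH work-up
Reagents that add atoms: none
Why: Hydride reduction of a γ-lactone to the 1,4-diol touches no stereocentre and uses no acid, and silyl ethers and benzylic ethers are inert to LiAlH4 at 0 °C.

Step 20
Reactants: 29 diol
Product: 31 (1S,2S,5S,6S)-6-DBF-2-G-3,7-dioxabicyclo[3.3.0]octane (both aryl groups endo), via primary mesylate 30 (not isolated)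
Conditions: MsCl (1.05 equiv), Et3N, CH2Cl2, −30 °C; then NaH, THF, 0 °C → rt
Reagents that add atoms: none
Why: Selective sulfonylation of the primary C8 hydroxyl followed by intramolecular Williamson etherification (5-exo-tet), in which the C6 alkoxide is the nucleophile and C8 the electrophile, so the C6–O7 bond is never broken and ring B stays endo.

Step 21
Reactants: 31 tris(silyl) furofuran
Product: 32 CNP0303197.1, 4-[(1S,2S,5S,6S)-6-{(2S,3S)-2-(4-hydroxy-3-methoxyphenyl)-3-(hydroxymethyl)-7-methoxy-2,3-dihydro-1-benzofuran-5-yl}-3,7-dioxabicyclo[3.3.0]octan-2-yl]-2-methoxyphenol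
Conditions: Bu4NF, AcOH (1:1), THF, 0 °C → rt
Reagents that add atoms: none
Why: Fluoride-induced cleavage of all three silyl ethers; the acetic acid buffer keeps the freed phenols protonated, so none of the para-hydroxybenzylic C–O bonds at C2 and C2' should open to a quinone methide and epimerise.

**Compound list**
1 | vanillin | COc1cc(C=O)ccc1O | starting material
2 | 3-methoxy-4-(triisopropylsilyloxy)benzaldehyde | COc1cc(C=O)ccc1O[Si](C(C)C)(C(C)C)C(C)C | intermediate
3 | [3-methoxy-4-(triisopropylsilyloxy)phenyl]methanol | COc1cc(CO)ccc1O[Si](C(C)C)(C(C)C)C(C)C | intermediate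
4 | 4-(bromomethyl)-2-methoxy-1-(triisopropylsilyloxy)benzene | COc1cc(CBr)ccc1O[Si](C(C)C)(C(C)C)C(C)C | intermediate
5 | 4-bromo-2-methoxyphenol | COc1cc(Br)ccc1O | starting material
6 | 4-bromo-2-iodo-6-methoxyphenol | COc1cc(Br)cc(I)c1O | intermediate
7 | 5-bromo-2-(G-methoxy)-1-iodo-3-methoxybenzene | COc1cc(Br)cc(I)c1OCc1ccc(O[Si](C(C)C)(C(C)C)C(C)C)c(OC)c1 | intermediate
8 | ethyl diazoacetate | CCOC(=O)C=[N+]=[N-] | starting material
9 | ethyl 2-[5-bromo-2-(G-methoxy)-3-methoxyphenyl]-2-diazoacetate | CCOC(=O)C(=[N+]=[N-])c1cc(Br)cc(OC)c1OCc1ccc(O[Si](C(C)C)(C(C)C)C(C)C)c(OC)c1 | intermediate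
10 | ethyl (2S,3R)-5-bromo-2-G-7-methoxy-2,3-dihydro-1-benzofuran-3-carboxylate (cis) | Brc1cc(OC)c2c(c1)[C@@H](C(=O)OCC)[C@@H](c1ccc(O[Si](C(C)C)(C(C)C)C(C)C)c(OC)c1)O2 | intermediate
11 | [(2S,3S)-5-bromo-2-G-7-methoxy-2,3-dihydro-1-benzofuran-3-yl]methanol (cis) | Brc1cc(OC)c2c(c1)[C@@H](CO)[C@@H](c1ccc(O[Si](C(C)C)(C(C)C)C(C)C)c(OC)c1)O2 | intermediate
12 | DBF-Br | Brc1cc(OC)c2c(c1)[C@@H](CO[Si](C(C)C)(C(C)C)C(C)C)[C@@H](c1ccc(O[Si](C(C)C)(C(C)C)C(C)C)c(OC)c1)O2 | intermediate
13 | DBF-Li (aryllithium) | [Li]c1cc(OC)c2c(c1)[C@@H](CO[Si](C(C)C)(C(C)C)C(C)C)[C@@H](c1ccc(O[Si](C(C)C)(C(C)C)C(C)C)c(OC)c1)O2 | intermediate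
14 | DBF-CHO | O=Cc1cc(OC)c2c(c1)[C@@H](CO[Si](C(C)C)(C(C)C)C(C)C)[C@@H](c1ccc(O[Si](C(C)C)(C(C)C)C(C)C)c(OC)c1)O2 | intermediate
15 | (S)-4-benzyloxazolidin-2-one | O=C1N[C@@H](Cc2ccccc2)CO1 | starting material
16 | pent-4-enoyl chloride | C=CCCC(=O)Cl | starting material
17 | (4S)-4-benzyl-3-(pent-4-enoyl)-1,3-oxazolidin-2-one | C=CCCC(=O)N1[C@@H](Cc2ccccc2)COC1=O | intermediate
18 | trimethylsilyl ether of 19 | C=CC[C@@H](C(=O)N1[C@@H](Cc2ccccc2)COC1=O)[C@H](O[Si](C)(C)C)c1cc(OC)c2c(c1)[C@@H](CO[Si](C(C)C)(C(C)C)C(C)C)[C@@H](c1ccc(O[Si](C(C)C)(C(C)C)C(C)C)c(OC)c1)O2 | intermediate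
19 | (4S)-4-benzyl-3-{(2R)-2-[(S)-DBF(hydroxy)methyl]pent-4-enoyl}-1,3-oxazolidin-2-one | C=CC[C@@H](C(=O)N1[C@@H](Cc2ccccc2)COC1=O)[C@H](O)c1cc(OC)c2c(c1)[C@@H](CO[Si](C(C)C)(C(C)C)C(C)C)[C@@H](c1ccc(O[Si](C(C)C)(C(C)C)C(C)C)c(OC)c1)O2 | intermediate
20 | (1S,2S)-1-DBF-2-(prop-2-en-1-yl)propane-1,3-diol | C=CC[C@@H](CO)[C@H](O)c1cc(OC)c2c(c1)[C@@H](CO[Si](C(C)C)(C(C)C)C(C)C)[C@@H](c1ccc(O[Si](C(C)C)(C(C)C)C(C)C)c(OC)c1)O2 | intermediate
21 | (4S,5S)-2,2-dibutyl-4-DBF-5-(prop-2-en-1-yl)-1,3,2-dioxastanninane | C=CC[C@H]1CO[Sn](CCCC)(CCCC)O[C@@H]1c1cc(OC)c2c(c1)[C@@H](CO[Si](C(C)C)(C(C)C)C(C)C)[C@@H](c1ccc(O[Si](C(C)C)(C(C)C)C(C)C)c(OC)c1)O2 | intermediate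
22 | (1S,2S)-1-DBF-2-[(G-methoxy)methyl]pent-4-en-1-ol | C=CC[C@@H](COCc1ccc(O[Si](C(C)C)(C(C)C)C(C)C)c(OC)c1)[C@H](O)c1cc(OC)c2c(c1)[C@@H](CO[Si](C(C)C)(C(C)C)C(C)C)[C@@H](c1ccc(O[Si](C(C)C)(C(C)C)C(C)C)c(OC)c1)O2 | intermediate
23 | (3S,4S)-4-DBF-4-hydroxy-3-[(G-methoxy)methyl]butanal | O=CC[C@@H](COCc1ccc(O[Si](C(C)C)(C(C)C)C(C)C)c(OC)c1)[C@H](O)c1cc(OC)c2c(c1)[C@@H](CO[Si](C(C)C)(C(C)C)C(C)C)[C@@H](c1ccc(O[Si](C(C)C)(C(C)C)C(C)C)c(OC)c1)O2 | intermediate
24 | (4S,5S)-5-DBF-4-[(G-methoxy)methyl]oxolan-2-ol (anomers) | COc1cc(COC[C@@H]2CC(O)O[C@@H]2c2cc(OC)c3c(c2)[C@@H](CO[Si](C(C)C)(C(C)C)C(C)C)[C@@H](c2ccc(O[Si](C(C)C)(C(C)C)C(C)C)c(OC)c2)O3)ccc1O[Si](C(C)C)(C(C)C)C(C)C | intermediate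
25 | (4S,5S)-5-DBF-4-[(G-methoxy)methyl]oxolan-2-one (cis) | COc1cc(COC[C@@H]2CC(=O)O[C@@H]2c2cc(OC)c3c(c2)[C@@H](CO[Si](C(C)C)(C(C)C)C(C)C)[C@@H](c2ccc(O[Si](C(C)C)(C(C)C)C(C)C)c(OC)c2)O3)ccc1O[Si](C(C)C)(C(C)C)C(C)C | intermediate
26 | 3-(trifluoroacetyl) derivative of 25 (C1 epimers and enol) | COc1cc(COC[C@@H]2C(C(=O)C(F)(F)F)C(=O)O[C@@H]2c2cc(OC)c3c(c2)[C@@H](CO[Si](C(C)C)(C(C)C)C(C)C)[C@@H](c2ccc(O[Si](C(C)C)(C(C)C)C(C)C)c(OC)c2)O3)ccc1O[Si](C(C)C)(C(C)C)C(C)C | intermediate
27 | (4S,5S)-3-diazo-5-DBF-4-[(G-methoxy)methyl]oxolan-2-one (cis) | COc1cc(COC[C@@H]2C(=[N+]=[N-])C(=O)O[C@@H]2c2cc(OC)c3c(c2)[C@@H](CO[Si](C(C)C)(C(C)C)C(C)C)[C@@H](c2ccc(O[Si](C(C)C)(C(C)C)C(C)C)c(OC)c2)O3)ccc1O[Si](C(C)C)(C(C)C)C(C)C | intermediate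
28 | (1R,2S,5S,6S)-6-DBF-2-G-3,7-dioxabicyclo[3.3.0]octan-8-one (endo,endo) | COc1cc([C@H]2OC[C@@H]3[C@H]2C(=O)O[C@@H]3c2cc(OC)c3c(c2)[C@@H](CO[Si](C(C)C)(C(C)C)C(C)C)[C@@H](c2ccc(O[Si](C(C)C)(C(C)C)C(C)C)c(OC)c2)O3)ccc1O[Si](C(C)C)(C(C)C)C(C)C | intermediate
29 | (S)-DBF[(3S,4S,5S)-5-G-4-(hydroxymethyl)oxolan-3-yl]methanol | COc1cc([C@H]2OC[C@@H]([C@H](O)c3cc(OC)c4c(c3)[C@@H](CO[Si](C(C)C)(C(C)C)C(C)C)[C@@H](c3ccc(O[Si](C(C)C)(C(C)C)C(C)C)c(OC)c3)O4)[C@H]2CO)ccc1O[Si](C(C)C)(C(C)C)C(C)C | intermediate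
30 | primary (C8) methanesulfonate of 29 | COc1cc([C@H]2OC[C@@H]([C@H](O)c3cc(OC)c4c(c3)[C@@H](CO[Si](C(C)C)(C(C)C)C(C)C)[C@@H](c3ccc(O[Si](C(C)C)(C(C)C)C(C)C)c(OC)c3)O4)[C@H]2COS(C)(=O)=O)ccc1O[Si](C(C)C)(C(C)C)C(C)C | intermediate
31 | (1S,2S,5S,6S)-6-DBF-2-G-3,7-dioxabicyclo[3.3.0]octane (endo,endo) | COc1cc([C@H]2OC[C@@H]3[C@H]2CO[C@@H]3c2cc(OC)c3c(c2)[C@@H](CO[Si](C(C)C)(C(C)C)C(C)C)[C@@H](c2ccc(O[Si](C(C)C)(C(C)C)C(C)C)c(OC)c2)O3)ccc1O[Si](C(C)C)(C(C)C)C(C)C | intermediate
32 | CNP0303197.1 | COc1cc([C@H]2OC[C@@H]3[C@H]2CO[C@@H]3c2cc(OC)c3c(c2)[C@@H](CO)[C@@H](c2ccc(O)c(OC)c2)O3)ccc1O | target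

**Step count**
Total: 21 steps. Longest linear sequence: 18 steps (1, 2, 5–10, 12–21).

**Steps most likely to fail**

Step 18. Ring B already sits on the concave face, so the folded arm may be slow to reach C1. A 1,2-hydride migration from C5, carbene coupling, or transfer of the other C2 hydrogen (loss of endo selectivity) could then take over.

The fallback sets out from 25 and returns at 28. It makes the same C1–C2 bond with reversed polarity.
- DDQ with MeOH and molecular sieves in CH2Cl2 at 0 °C should oxidise the ring-A benzylic ether of 25 to the mixed methyl acetal F1.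
- Me3SiOTf and iPr2NEt in CH2Cl2 at −78 °C should then turn the lactone into the trimethylsilyl ketene acetal F2 and ionise the acetal.
- C1 should add to the C2 oxocarbenium ion in an intramolecular Mukaiyama aldol-type addition to give 28.
- The tether again enforces cis fusion, and kinetic closures of this kind in the furofuran series favour the endo aryl group.

Step 20. Competing sulfonylation and ionisation at the electron-rich C6 carbinol would route the closure through a benzylic cation and erode the endo placement of ring B. Strain in the all-cis array may also slow the displacement.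

The fallback sets out from 28 and returns at 31. It never breaks the C6–O7 bond.
- iBu2AlH in toluene at −78 °C should stop at the lactol F3.
- Et3SiH with BF3·OEt2 in CH2Cl2 at −78 °C should reduce its C8 oxocarbenium ion to the methylene group of 31 (ionic reduction).
- The reaction is quenched cold, so the Lewis acid has no time to open the endo benzylic ethers.

Step 6. Oxidative addition and coupling at the hindered, electron-rich aryl iodide may be slow, and palladium may strip nitrogen from the diazo compounds.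

The fallback sets out from 7 and returns at 9.
- Iodine–magnesium exchange with iPrMgCl·LiCl in THF at −40 °C, selective for C–I, should give the arylmagnesium chloride F4.
- Acylation with diethyl oxalate should give the α-keto ester F5.
- Condensation with TsNHNH2 in MeOH should give the tosylhydrazone F6.
- Bamford–Stevens elimination with DBU in CH2Cl2 at room temperature should deliver 9.

**Further compounds**
F1 | step 18 | mixed methyl acetal of 25 at C2 (epimers) | COc1cc(C(OC)OC[C@@H]2CC(=O)O[C@@H]2c2cc(OC)c3c(c2)[C@@H](CO[Si](C(C)C)(C(C)C)C(C)C)[C@@H](c2ccc(O[Si](C(C)C)(C(C)C)C(C)C)c(OC)c2)O3)ccc1O[Si](C(C)C)(C(C)C)C(C)C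
F2 | step 18 | trimethylsilyl ketene acetal of F1 | COc1cc(C(OC)OC[C@@H]2C=C(O[Si](C)(C)C)O[C@@H]2c2cc(OC)c3c(c2)[C@@H](CO[Si](C(C)C)(C(C)C)C(C)C)[C@@H](c2ccc(O[Si](C(C)C)(C(C)C)C(C)C)c(OC)c2)O3)ccc1O[Si](C(C)C)(C(C)C)C(C)C
F3 | step 20 | 6-DBF-2-G-3,7-dioxabicyclo[3.3.0]octan-8-ol (lactol of 28, anomers) | COc1cc([C@H]2OC[C@@H]3[C@H]2C(O)O[C@@H]3c2cc(OC)c3c(c2)[C@@H](CO[Si](C(C)C)(C(C)C)C(C)C)[C@@H](c2ccc(O[Si](C(C)C)(C(C)C)C(C)C)c(OC)c2)O3)ccc1O[Si](C(C)C)(C(C)C)C(C)C
F4 | step 6 | [5-bromo-2-(G-methoxy)-3-methoxyphenyl]magnesium chloride | Cl[Mg]c1cc(Br)cc(OC)c1OCc1ccc(O[Si](C(C)C)(C(C)C)C(C)C)c(OC)c1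
F5 | step 6 | ethyl 2-[5-bromo-2-(G-methoxy)-3-methoxyphenyl]-2-oxoacetate | CCOC(=O)C(=O)c1cc(Br)cc(OC)c1OCc1ccc(O[Si](C(C)C)(C(C)C)C(C)C)c(OC)c1
F6 | step 6 | tosylhydrazone of F5 | CCOC(=O)C(=NNS(=O)(=O)c1ccc(C)cc1)c1cc(Br)cc(OC)c1OCc1ccc(O[Si](C(C)C)(C(C)C)C(C)C)c(OC)c1
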